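**Strategy.** Everything rests on forming the pyranone (ring B) last, at O1–C2 and C3=C4, from a 2,6-dihydroxy-4-alkoxybenzaldehyde that already carries the complete, protected side chain. The formyl carbon (future C4) sits on the carbon that becomes C4a, flanked by two equivalent phenol carbons (future C5 and C8a) and para to the ether carbon C7, so whichever phenol is acylated, only the 5-hydroxy-7-alkoxycoumarin can result. One operation with Ph3P=C=C=O forms the lactone ester bond and closes ring B by intramolecular Wittig olefination. The side chain is built from D-erythronolactone acetonide by acetylide displacement and two zirconium-catalysed carboaluminations and joined by Mitsunobu etherification.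

Key step: step 11

Remark: the side chain is numbered C1′ (OCH2) to C11′ (CMe2OH); C1, C2, C3 and C4 of lactone 1 become C11′, C10′, C9′ and C8′, which maps the (2R,3R) lactone onto the (9′R,10′R) erythro triol without any inversion.

**Step 1**
Reactants: 1 2,3-O-isopropylidene-D-erythronolactone
Product: 3 2-[(4R,5R)-5-(hydroxymethyl)-2,2-dimethyl-1,3-dioxolan-4-yl]propan-2-ol, via methyl ketone 2 (not isolated)
Conditions: MeMgBr (3.5 equiv), THF, 0 °C → rt; aq NH4Cl
Reagents that add atoms: methylmagnesium bromide, C[Mg]Br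
Why: Double Grignard addition to a γ-lactone (through the ketone) creates the achiral tertiary carbinol C11′ and frees the primary hydroxyl, while C2 and C3 of the lactone are untouched and become C10′ and C9′.

**Step 2**
Reactants: 3 diol
Product: 4 (4R,5R)-2,2-dimethyl-4-[2-(triethylsilyloxy)propan-2-yl]-5-[(triethylsilyloxy)methyl]-1,3-dioxolane
Conditions: TESOTf (2.5 equiv), 2,6-lutidine, CH2Cl2, −78 → 0 °C
Reagents that add atoms: triethylsilyl trifluoromethanesulfonate, CC[Si](CC)(CC)OS(=O)(=O)C(F)(F)F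
Why: Silyl triflate silylation caps even the hindered tertiary alcohol, and both hydroxyls are protected because activating the primary hydroxyl of the free 1,4-diol would invite cyclisation to a tetrahydrofuran.

**Step 3**
Reactants: 4 bis(triethylsilyl) ether
Product: 5 {(4R,5R)-2,2-dimethyl-5-[2-(triethylsilyloxy)propan-2-yl]-1,3-dioxolan-4-yl}methanol
Conditions: PPTS (0.1 equiv), MeOH/CH2Cl2 (1:1), 0 °C
Reagents that add atoms: none
Why: Acid-catalysed methanolysis of silyl ethers depends strongly on steric hindrance, so the primary triethylsilyl ether should be cleaved at 0 °C while the tertiary one and the acetonide remain.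

**Step 4**
Reactants: 5 primary alcohol
Product: 7 (4R,5R)-2,2-dimethyl-4-[2-(triethylsilyloxy)propan-2-yl]-5-[3-(trimethylsilyl)prop-2-yn-1-yl]-1,3-dioxolane, via triflate 6 (not isolated)
Conditions: Tf2O, 2,6-lutidine, CH2Cl2, −78 °C; then cannulated into LiC≡CSiMe3 (3 equiv; from Me3SiC≡CH, n-BuLi), THF/DMPU, −78 → −20 °C
Reagents that add atoms: ethynyltrimethylsilane (used as its lithium acetylide), C#C[Si](C)(C)C
Why: SN2 alkynylation of a primary triflate by a lithium acetylide in THF/DMPU is the dependable substitution at a carbon β to a dioxolane oxygen, and the cold, immediate use of the triflate should outrun participation by the neighbouring silyl ether; the adjacent stereocentre C9′ is not involved.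

**Step 5**
Reactants: 7 silylated alkyne
Product: 8 (4R,5R)-2,2-dimethyl-4-(prop-2-yn-1-yl)-5-[2-(triethylsilyloxy)propan-2-yl]-1,3-dioxolane
Conditions: K2CO3, MeOH, rt
Reagents that add atoms: none
Why: Base-catalysed protodesilylation cleaves the C(sp)–Si bond selectively, since the silyl ether on oxygen and the acetonide are inert to K2CO3 in methanol.

**Step 6**
Reactants: 8 terminal alkyne
Product: 10 (4R,5R)-4-[(2E)-3-iodo-2-methylprop-2-en-1-yl]-2,2-dimethyl-5-[2-(triethylsilyloxy)propan-2-yl]-1,3-dioxolane, via alkenylalane 9 (not isolated)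
Conditions: AlMe3 (2.5 equiv), Cp2ZrCl2 (0.2 equiv), H2O (1 equiv), CH2Cl2, −20 °C; then I2, THF, −20 → 0 °C
Reagents that add atoms: trimethylaluminium, C[Al](C)C; iodine, II
Why: Negishi carboalumination adds methyl and aluminium syn across the alkyne with methyl on the internal carbon, and iodinolysis with retention fixes the (E)-C6′=C7′ olefin; the water-accelerated variant runs cold and should spare the acetonide.

**Step 7**
Reactants: 10 (E)-alkenyl iodide; 11 (4-bromobut-1-yn-1-yl)trimethylsilane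
Product: 13 (4R,5R)-2,2-dimethyl-4-[(2E)-2-methyl-7-(trimethylsilyl)hept-2-en-6-yn-1-yl]-5-[2-(triethylsilyloxy)propan-2-yl]-1,3-dioxolane, via organozinc bromide 12 (not isolated)
Conditions: 11, Zn dust, LiCl, THF, 50 °C; then 10, Pd(PPh3)4 (5 mol %), THF, rt
Reagents that add atoms: none
Why: Negishi cross-coupling of an alkenyl iodide with a homopropargylic alkylzinc halide forms the C5′–C6′ bond with retention of olefin geometry and tolerates the silyl ether and the acetal.

**Step 8**
Reactants: 13 silylated enyne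
Product: 14 (4R,5R)-2,2-dimethyl-4-[(2E)-2-methylhept-2-en-6-yn-1-yl]-5-[2-(triethylsilyloxy)propan-2-yl]-1,3-dioxolane
Conditions: K2CO3, MeOH, rt
Reagents that add atoms: none
Why: Base-catalysed protodesilylation of the alkynylsilane frees the terminal alkyne without touching the olefin, the silyl ether or the acetonide.

**Step 9**
Reactants: 14 terminal enyne
Product: 17 (2E,6E)-8-{(4R,5R)-2,2-dimethyl-5-[2-(triethylsilyloxy)propan-2-yl]-1,3-dioxolan-4-yl}-3,7-dimethylocta-2,6-dien-1-ol, via alkenylalane 15 (not isolated), via lithium aluminate 16 (not isolated)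
Conditions: AlMe3 (2.5 equiv), Cp2ZrCl2 (0.2 equiv), H2O (1 equiv), CH2Cl2, −20 °C; volatiles removed; n-BuLi, THF, −78 °C; (CH2O)n, −78 °C → rt; aq work-up
Reagents that add atoms: trimethylaluminium, C[Al](C)C; paraformaldehyde (as formaldehyde), C=O
Why: A second Negishi carboalumination of the terminal alkyne (the trisubstituted olefin is inert), activation as the lithium aluminate and hydroxymethylation with formaldehyde set the (E)-C2′=C3′ olefin by syn addition and deliver the primary allylic alcohol.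

**Step 10**
Reactants: 17 allylic alcohol; 18 2,4,6-trihydroxybenzaldehyde
Product: 19 4-{[(2E,6E)-8-{(4R,5R)-2,2-dimethyl-5-[2-(triethylsilyloxy)propan-2-yl]-1,3-dioxolan-4-yl}-3,7-dimethylocta-2,6-dien-1-yl]oxy}-2,6-dihydroxybenzaldehyde
Conditions: 18 (2.5 equiv), PPh3, DIAD, THF, 0 °C → rt
Reagents that add atoms: none
Why: Mitsunobu etherification should engage the 4-hydroxyl, the most acidic and least hindered phenol (the ortho hydroxyls are tied to the formyl group), the primary allylic alcohol reacting by direct SN2 displacement while the excess of the cheap phenol suppresses double alkylation.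

**Step 11**
Reactants: 19 2,6-dihydroxy-4-alkoxybenzaldehyde; 20 (triphenylphosphoranylidene)ketene
Product: 22 7-{[(2E,6E)-8-{(4R,5R)-2,2-dimethyl-5-[2-(triethylsilyloxy)propan-2-yl]-1,3-dioxolan-4-yl}-3,7-dimethylocta-2,6-dien-1-yl]oxy}-5-hydroxy-2H-chromen-2-one, via aryl ylide ester 21 (not isolated)
Conditions: 20 (1.1 equiv, slow addition), toluene, 90 °C
Reagents that add atoms: none
Why: A phenol O–H adds across the C=C of the cumulated ylide to give the aryl (triphenylphosphoranylidene)acetate 21 (O1–C2 bond), whose stabilised ylide carbon attacks the neighbouring formyl group and expels Ph3PO to form C3=C4. The closest known reaction type is the coumarin synthesis from 2-hydroxybenzaldehydes and Ph3P=C=C=O by tandem O-acylation and intramolecular Wittig olefination. Ring B closes by 6-exo-trig attack of the ylide carbon on the aldehyde, and the six-membered ring allows only the cis olefin of the lactone. No stereocentre is created, and C9′ and C10′ are remote and untouched under these neutral conditions. Regiochemistry needs no control because the formyl carbon is flanked by two equivalent phenols, and single acylation is favoured by slow addition of about one equivalent of 20 and by the absence of any other free hydroxyl (tertiary alcohol silylated, diol as acetonide). At 90 °C the aryl allyl ether stays far below the temperature of Claisen rearrangement, and the acetonide, silyl ether and both chain olefins are inert.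

**Step 12**
Reactants: 22 protected coumarin
Product: 23 5-hydroxy-7-{[(2E,6E,9R,10R)-9,10,11-trihydroxy-3,7,11-trimethyldodeca-2,6-dien-1-yl]oxy}-2H-chromen-2-one (CNP0174708.3)
Conditions: 1 M aq HCl/THF (1:3), rt
Reagents that add atoms: none
Why: Acid-catalysed hydrolysis removes the triethylsilyl ether and the dioxolane acetal in one pot under dilute conditions that geranyl-type aryl ethers, the coumarin lactone and trisubstituted olefins tolerate, and no stereocentre is touched.

**Compound list**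
1 | 2,3-O-isopropylidene-D-erythronolactone, (3aR,6aR)-2,2-dimethyldihydrofuro[3,4-d][1,3]dioxol-4(3aH)-one | C1[C@@H](OC(C)(C)O2)[C@@H]2C(=O)O1 | starting material
2 | 1-[(4R,5R)-5-(hydroxymethyl)-2,2-dimethyl-1,3-dioxolan-4-yl]ethan-1-one (present as its magnesium alkoxide, not isolated) | OC[C@@H](OC(C)(C)O1)[C@@H]1C(C)=O | intermediate
3 | 2-[(4R,5R)-5-(hydroxymethyl)-2,2-dimethyl-1,3-dioxolan-4-yl]propan-2-ol | OC[C@@H](OC(C)(C)O1)[C@@H]1C(C)(C)O | intermediate
4 | (4R,5R)-2,2-dimethyl-4-[2-(triethylsilyloxy)propan-2-yl]-5-[(triethylsilyloxy)methyl]-1,3-dioxolane | CC[Si](CC)(CC)OC[C@@H](OC(C)(C)O1)[C@@H]1C(C)(C)O[Si](CC)(CC)CC | intermediate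
5 | {(4R,5R)-2,2-dimethyl-5-[2-(triethylsilyloxy)propan-2-yl]-1,3-dioxolan-4-yl}methanol | OC[C@@H](OC(C)(C)O1)[C@@H]1C(C)(C)O[Si](CC)(CC)CC | intermediate
6 | {(4R,5R)-2,2-dimethyl-5-[2-(triethylsilyloxy)propan-2-yl]-1,3-dioxolan-4-yl}methyl trifluoromethanesulfonate (not isolated) | O=S(=O)(OC[C@@H](OC(C)(C)O1)[C@@H]1C(C)(C)O[Si](CC)(CC)CC)C(F)(F)F | intermediate
7 | (4R,5R)-2,2-dimethyl-4-[2-(triethylsilyloxy)propan-2-yl]-5-[3-(trimethylsilyl)prop-2-yn-1-yl]-1,3-dioxolane | C[Si](C)(C)C#CC[C@@H](OC(C)(C)O1)[C@@H]1C(C)(C)O[Si](CC)(CC)CC | intermediate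
8 | (4R,5R)-2,2-dimethyl-4-(prop-2-yn-1-yl)-5-[2-(triethylsilyloxy)propan-2-yl]-1,3-dioxolane | C#CC[C@@H](OC(C)(C)O1)[C@@H]1C(C)(C)O[Si](CC)(CC)CC | intermediate
9 | dimethyl[(1E)-3-{(4R,5R)-2,2-dimethyl-5-[2-(triethylsilyloxy)propan-2-yl]-1,3-dioxolan-4-yl}-2-methylprop-1-en-1-yl]alane (not isolated) | C[Al](C)/C=C(\C)C[C@@H](OC(C)(C)O1)[C@@H]1C(C)(C)O[Si](CC)(CC)CC | intermediate
10 | (4R,5R)-4-[(2E)-3-iodo-2-methylprop-2-en-1-yl]-2,2-dimethyl-5-[2-(triethylsilyloxy)propan-2-yl]-1,3-dioxolane | I/C=C(\C)C[C@@H](OC(C)(C)O1)[C@@H]1C(C)(C)O[Si](CC)(CC)CC | intermediate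
11 | (4-bromobut-1-yn-1-yl)trimethylsilane | C[Si](C)(C)C#CCCBr | starting material
12 | bromo[4-(trimethylsilyl)but-3-yn-1-yl]zinc (not isolated) | C[Si](C)(C)C#CCC[Zn]Br | intermediate
13 | (4R,5R)-2,2-dimethyl-4-[(2E)-2-methyl-7-(trimethylsilyl)hept-2-en-6-yn-1-yl]-5-[2-(triethylsilyloxy)propan-2-yl]-1,3-dioxolane | C[Si](C)(C)C#CCC/C=C(\C)C[C@@H](OC(C)(C)O1)[C@@H]1C(C)(C)O[Si](CC)(CC)CC | intermediate
14 | (4R,5R)-2,2-dimethyl-4-[(2E)-2-methylhept-2-en-6-yn-1-yl]-5-[2-(triethylsilyloxy)propan-2-yl]-1,3-dioxolane | C#CCC/C=C(\C)C[C@@H](OC(C)(C)O1)[C@@H]1C(C)(C)O[Si](CC)(CC)CC | intermediate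
15 | dimethyl[(1E,5E)-7-{(4R,5R)-2,2-dimethyl-5-[2-(triethylsilyloxy)propan-2-yl]-1,3-dioxolan-4-yl}-2,6-dimethylhepta-1,5-dien-1-yl]alane (not isolated) | C[Al](C)/C=C(\C)CC/C=C(\C)C[C@@H](OC(C)(C)O1)[C@@H]1C(C)(C)O[Si](CC)(CC)CC | intermediate
16 | lithium butyl(dimethyl)[(1E,5E)-7-{(4R,5R)-2,2-dimethyl-5-[2-(triethylsilyloxy)propan-2-yl]-1,3-dioxolan-4-yl}-2,6-dimethylhepta-1,5-dien-1-yl]aluminate (not isolated) | [Li+].CCCC[Al-](C)(C)/C=C(\C)CC/C=C(\C)C[C@@H](OC(C)(C)O1)[C@@H]1C(C)(C)O[Si](CC)(CC)CC | intermediate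
17 | (2E,6E)-8-{(4R,5R)-2,2-dimethyl-5-[2-(triethylsilyloxy)propan-2-yl]-1,3-dioxolan-4-yl}-3,7-dimethylocta-2,6-dien-1-ol | OC/C=C(\C)CC/C=C(\C)C[C@@H](OC(C)(C)O1)[C@@H]1C(C)(C)O[Si](CC)(CC)CC | intermediate
18 | 2,4,6-trihydroxybenzaldehyde | O=Cc1c(O)cc(O)cc1O | starting material
19 | 4-{[(2E,6E)-8-{(4R,5R)-2,2-dimethyl-5-[2-(triethylsilyloxy)propan-2-yl]-1,3-dioxolan-4-yl}-3,7-dimethylocta-2,6-dien-1-yl]oxy}-2,6-dihydroxybenzaldehyde | O=Cc1c(O)cc(OC/C=C(\C)CC/C=C(\C)C[C@@H](OC(C)(C)O2)[C@@H]2C(C)(C)O[Si](CC)(CC)CC)cc1O | intermediate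
20 | (triphenylphosphoranylidene)ketene | O=C=C=P(c1ccccc1)(c1ccccc1)c1ccccc1 | starting material
21 | 2-formyl-3-hydroxy-5-{[(2E,6E)-8-{(4R,5R)-2,2-dimethyl-5-[2-(triethylsilyloxy)propan-2-yl]-1,3-dioxolan-4-yl}-3,7-dimethylocta-2,6-dien-1-yl]oxy}phenyl (triphenylphosphoranylidene)acetate (not isolated) | O=Cc1c(O)cc(OC/C=C(\C)CC/C=C(\C)C[C@@H](OC(C)(C)O2)[C@@H]2C(C)(C)O[Si](CC)(CC)CC)cc1OC(=O)C=P(c1ccccc1)(c1ccccc1)c1ccccc1 | intermediate
22 | 7-{[(2E,6E)-8-{(4R,5R)-2,2-dimethyl-5-[2-(triethylsilyloxy)propan-2-yl]-1,3-dioxolan-4-yl}-3,7-dimethylocta-2,6-dien-1-yl]oxy}-5-hydroxy-2H-chromen-2-one | C/C(=C\COc1cc(O)c2ccc(=O)oc2c1)CC/C=C(\C)C[C@@H](OC(C)(C)O3)[C@@H]3C(C)(C)O[Si](CC)(CC)CC | intermediate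
23 | 5-hydroxy-7-{[(2E,6E,9R,10R)-9,10,11-trihydroxy-3,7,11-trimethyldodeca-2,6-dien-1-yl]oxy}-2H-chromen-2-one | C/C(=C\COc1cc(O)c2ccc(=O)oc2c1)CC/C=C(\C)C[C@@H](O)[C@@H](O)C(C)(C)O | target

**Totals.** Total step count: 12. Longest linear sequence: 12 steps (1 → 23).

**Steps most likely to fail**

Step 11. The chelated, electron-rich aldehyde may olefinate slowly after O-acylation, while the acidic second phenol protonates the ylide or is acylated by a second molecule of 20, so that material stalls at the ester stage. The fallback sets out from 19 and separates olefination from lactonisation. An intermolecular Wittig reaction with methyl (triphenylphosphoranylidene)acetate (toluene, 80 °C) should give methyl (2E)-3-(2,6-dihydroxy-4-{[(2E,6E)-8-{(4R,5R)-2,2-dimethyl-5-[2-(triethylsilyloxy)propan-2-yl]-1,3-dioxolan-4-yl}-3,7-dimethylocta-2,6-dien-1-yl]oxy}phenyl)prop-2-enoate F1. Irradiation of F1 at 365 nm in dilute MeCN at rt should isomerise the cinnamate to the Z form, which lactonises onto either of the equivalent phenols with loss of methanol. The fallback comes back to the route at 22.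

Step 10. Site selectivity may erode (etherification at an ortho hydroxyl or twice), or the allylic oxyphosphonium ion may be captured with transposition. The fallback sets out from 17 and replaces the redox condensation by alkylation of a phenoxide. PPh3/CBr4 (CH2Cl2, 0 °C) should give (4R,5R)-4-[(2E,6E)-8-bromo-2,6-dimethylocta-2,6-dien-1-yl]-2,2-dimethyl-5-[2-(triethylsilyloxy)propan-2-yl]-1,3-dioxolane F2. F2 is then used to alkylate an excess of 18 with CsHCO3 in MeCN at 40 °C, where only the most acidic para hydroxyl is ionised. The fallback comes back to the route at 19.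

Step 4. The crowded primary triflate, cis to the bulky silyloxypropyl group, may be consumed by intramolecular displacement by the silyl ether oxygen or by elimination before the acetylide reacts. The fallback sets out from 5 and builds the propargyl unit by carbonyl homologation instead of substitution:
- Dess–Martin oxidation should give (4S,5R)-2,2-dimethyl-5-[2-(triethylsilyloxy)propan-2-yl]-1,3-dioxolane-4-carbaldehyde F3.
- Wittig reaction with Ph3P=CHOMe (from (methoxymethyl)triphenylphosphonium chloride and KN(SiMe3)2, THF, −78 → 0 °C) should give (4R,5R)-4-(2-methoxyethenyl)-2,2-dimethyl-5-[2-(triethylsilyloxy)propan-2-yl]-1,3-dioxolane F4 as an E/Z mixture.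
- Enol ether hydrolysis with Hg(OAc)2 in aqueous THF, then KI, should give 2-{(4R,5R)-2,2-dimethyl-5-[2-(triethylsilyloxy)propan-2-yl]-1,3-dioxolan-4-yl}acetaldehyde F5.
- Seyferth–Gilbert homologation with the Ohira–Bestmann reagent (K2CO3, MeOH, 0 °C → rt) converts F5 into the terminal alkyne.

The fallback comes back to the route at 8.

**Further compounds**
F1 | step 11 | methyl (2E)-3-(2,6-dihydroxy-4-{[(2E,6E)-8-{(4R,5R)-2,2-dimethyl-5-[2-(triethylsilyloxy)propan-2-yl]-1,3-dioxolan-4-yl}-3,7-dimethylocta-2,6-dien-1-yl]oxy}phenyl)prop-2-enoate | COC(=O)/C=C/c1c(O)cc(OC/C=C(\C)CC/C=C(\C)C[C@@H](OC(C)(C)O2)[C@@H]2C(C)(C)O[Si](CC)(CC)CC)cc1O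
F2 | step 10 | (4R,5R)-4-[(2E,6E)-8-bromo-2,6-dimethylocta-2,6-dien-1-yl]-2,2-dimethyl-5-[2-(triethylsilyloxy)propan-2-yl]-1,3-dioxolane | BrC/C=C(\C)CC/C=C(\C)C[C@@H](OC(C)(C)O1)[C@@H]1C(C)(C)O[Si](CC)(CC)CC
F3 | step 4 | (4S,5R)-2,2-dimethyl-5-[2-(triethylsilyloxy)propan-2-yl]-1,3-dioxolane-4-carbaldehyde | O=C[C@@H](OC(C)(C)O1)[C@@H]1C(C)(C)O[Si](CC)(CC)CC
F4 | step 4 | (4R,5R)-4-(2-methoxyethenyl)-2,2-dimethyl-5-[2-(triethylsilyloxy)propan-2-yl]-1,3-dioxolane (E/Z mixture) | COC=C[C@@H](OC(C)(C)O1)[C@@H]1C(C)(C)O[Si](CC)(CC)CC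
F5 | step 4 | 2-{(4R,5R)-2,2-dimethyl-5-[2-(triethylsilyloxy)propan-2-yl]-1,3-dioxolan-4-yl}acetaldehyde | O=CC[C@@H](OC(C)(C)O1)[C@@H]1C(C)(C)O[Si](CC)(CC)CC
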